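Chroman-2-one numbering is used (O1, C2, C3, C4, C4a, C5 to C8, C8a). Ring A is the benzo ring, ring B the 4-hydroxyphenyl group, ring C the lactone and ring D the 4-methoxy-2-pyranone. The target is 4R.
Late disconnections: first the two O-benzyl groups, then the C4–ring B bond, made by enantioselective rhodium-catalysed 1,4-arylation of a 4-unsubstituted coumarin, which sets C4. The coumarin comes from its 3,4-dihydro form by dehydrogenation.
Key disconnection: ring C of the dihydrocoumarin is cut at C3–C2 and at O1–C8a, which frees CO2 and an ortho-bromostyrene. In the forward direction this is a formal (4+2) annulation of the unit C3=C4–C4a=C8a with one C=O of CO2, run in one flask as hydroboration, copper-catalysed carboxylation and copper-catalysed C–O coupling.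
Enabling feature: on ring A, C8a is ortho to the side chain on C4a and para to C6, which bears the electron-poor ring D. The chain end C3 (nucleophilic after hydroboration) and C8a (electrophilic as C–Br, activated by ring D) are therefore exactly one O–C(=O) unit apart and close the six-membered ring C.
Ring order: ring A is bought with F, Br and CH3 in place. Ring D is built on its formyl group (vinylogous aldol/lactonisation, then dehydrogenation), ring C follows in the key step, and ring B is attached last.

Key step: step 6

Assumption: 4-bromo-2-fluoro-6-methylbenzaldehyde is taken as a catalogue building block, and the facial sense of (R)-SEGPHOS is carried over from 4-unsubstituted coumarins that lack the 5-methyl group (if it inverts, (S)-SEGPHOS is used).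

Step 1
Reactants: 1 4-bromo-2-fluoro-6-methylbenzaldehyde
Product: 2 2-(benzyloxy)-4-bromo-6-methylbenzaldehyde
Conditions: BnOH, Cs2CO3, DMF, 80 °C
Reagents that add atoms: benzyl alcohol OCc1ccccc1
Why: Nucleophilic aromatic substitution (addition–elimination): fluoride ortho to the formyl group is by far the best leaving group on the ring, so benzyl oxide should replace it and leave the C–Br bond untouched.

Step 2
Reactants: 2 2-(benzyloxy)-4-bromo-6-methylbenzaldehyde
Product: 3 6-(benzyloxy)-4-bromo-3-iodo-2-methylbenzaldehyde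
Conditions: N-iodosuccinimide, CF3CO2H (cat.), MeCN, 0 °C to rt
Reagents that add atoms: N-iodosuccinimide O=C1CCC(=O)N1I
Why: Electrophilic aromatic iodination: the benzyloxy group directs para, to the carbon that is also ortho to the methyl group and meta to the formyl group, in line with the para halogenation of 3,5-disubstituted anisoles by N-halosuccinimides in acetonitrile.

Step 3
Reactants: 3 6-(benzyloxy)-4-bromo-3-iodo-2-methylbenzaldehyde, 4 methyl (E)-3-methoxybut-2-enoate
Product: 6 rac-6-[6-(benzyloxy)-4-bromo-3-iodo-2-methylphenyl]-4-methoxy-5,6-dihydro-2H-pyran-2-one, via lithium dienolate 5 (not isolated)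
Conditions: 4, LiN(iPr)2, THF, -78 °C; then 3, -78 °C to rt; AcOH quench
Reagents that add atoms: LiN(iPr)2 [Li+].CC(C)[N-]C(C)C (lithium of 5 only)
Why: Vinylogous aldol addition of the γ-carbon of dienolate 5 to the aldehyde, followed by lactonisation of the alkoxide onto the cis ester (the classical kavalactone ring synthesis); the new carbinol stereocentre forms as a racemate and is erased in step 4.

Step 4
Reactants: 6 rac-6-[6-(benzyloxy)-4-bromo-3-iodo-2-methylphenyl]-4-methoxy-5,6-dihydro-2H-pyran-2-one
Product: 7 6-[6-(benzyloxy)-4-bromo-3-iodo-2-methylphenyl]-4-methoxy-2H-pyran-2-one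
Conditions: DDQ, 1,4-dioxane, reflux
Reagents that add atoms: none
Why: DDQ dehydrogenation: hydride loss from the allylic CH2 next to the enol ether and proton loss from the benzylic CH should give the aromatic 2-pyranone ring D, whose formation is the driving force.

Step 5
Reactants: 7 6-[6-(benzyloxy)-4-bromo-3-iodo-2-methylphenyl]-4-methoxy-2H-pyran-2-one
Product: 8 6-[6-(benzyloxy)-4-bromo-3-ethenyl-2-methylphenyl]-4-methoxy-2H-pyran-2-one
Conditions: Bu3SnCH=CH2, Pd2(dba)3, AsPh3, CuI (cat.), DMF, 50 °C
Reagents that add atoms: tributyl(vinyl)stannane C=C[Sn](CCCC)(CCCC)CCCC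
Why: Stille coupling: zerovalent palladium adds to the C–I bond much faster than to the neighbouring C–Br bond, and the neutral conditions spare ring D.

Step 6
Reactants: 8 6-[6-(benzyloxy)-4-bromo-3-ethenyl-2-methylphenyl]-4-methoxy-2H-pyran-2-one, 9 carbon dioxide
Product: 12 7-(benzyloxy)-6-(4-methoxy-2-oxo-2H-pyran-6-yl)-5-methylchroman-2-one, via B-alkyl-9-BBN adduct 10 (not isolated), via potassium carboxylate 11 (not isolated)
Conditions: 9-BBN-H dimer, THF, 0 to 60 °C; then KOtBu, CuOAc (10 mol%), 1,10-phenanthroline (10 mol%), CO2 (1 atm), toluene, 100 °C; then DMF, 120 °C (one flask)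
Reagents that add atoms: 9-BBN-H [H]B1C2CCCC1CCC2 (boron unit of 10 only); KOtBu CC(C)(C)[O-].[K+] (potassium of 11 only)
Why: Proposed new method: 9-BBN-H adds anti-Markovnikov to the vinyl group and puts boron on C3 (10), tert-butoxide activation passes the alkyl group to phenanthroline-bound monovalent copper, and the alkylcopper inserts CO2, which makes the C3–C2 bond and gives carboxylate 11. The copper carboxylate then adds oxidatively to the neighbouring C8a–Br bond, and C–O reductive elimination from the seven-membered trivalent copper ring makes the O1–C8a bond and releases KBr. The closest known reaction types are the copper-catalysed carboxylation of B-alkyl-9-BBN compounds with CO2 and the Ullmann-type intramolecular O-arylation of carboxylates with aryl halides; new is their merger under one catalyst, so that CO2 is stitched as an O–C(=O) unit between a C–B and a C–Br bond. Ring C closes in a 6-exo mode by ipso substitution at C8a. No stereocentre is formed, since C4 is still a CH2 group. The step needs chemoselective hydroboration (the monosubstituted vinyl group reacts far faster than the lactone carbonyl and the trisubstituted, electron-poor double bonds of ring D), a C8a–Br bond that waits until the carboxylate is in place (closure of the alkylcopper on C8a would need a four-membered ring, and CO2 is in large excess) and a fast last coupling, which the ortho tether and the electron-poor ring D para to C8a secure.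

Step 7
Reactants: 12 7-(benzyloxy)-6-(4-methoxy-2-oxo-2H-pyran-6-yl)-5-methylchroman-2-one
Product: 13 7-(benzyloxy)-6-(4-methoxy-2-oxo-2H-pyran-6-yl)-5-methyl-2H-chromen-2-one
Conditions: DDQ, 1,4-dioxane, reflux
Reagents that add atoms: none
Why: DDQ dehydrogenation of a dihydrocoumarin: hydride abstraction at C4 is helped by the C7 benzyloxy group para to C4a, and proton loss from C3 gives the conjugated coumarin.

Step 8
Reactants: 13 7-(benzyloxy)-6-(4-methoxy-2-oxo-2H-pyran-6-yl)-5-methyl-2H-chromen-2-one, 14 [4-(benzyloxy)phenyl]boronic acid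
Product: 15 (4R)-7-(benzyloxy)-4-[4-(benzyloxy)phenyl]-6-(4-methoxy-2-oxo-2H-pyran-6-yl)-5-methylchroman-2-one
Conditions: Rh(acac)(C2H4)2 (3 mol%), (R)-SEGPHOS (3.3 mol%), 14 (5 equiv), 1,4-dioxane/H2O, 60 °C
Reagents that add atoms: none
Why: Hayashi–Miyaura asymmetric 1,4-addition: the aryl–rhodium species adds to C4 of the C3=C4 bond on the face left open by (R)-SEGPHOS, which sets 4R (sense taken from the parent coumarins), and water releases the product, while ring D is spared because its β-carbon bears OMe and its δ-carbon is fully substituted.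

Step 9
Reactants: 15 (4R)-7-(benzyloxy)-4-[4-(benzyloxy)phenyl]-6-(4-methoxy-2-oxo-2H-pyran-6-yl)-5-methylchroman-2-one
Product: 16 (4R)-7-hydroxy-4-(4-hydroxyphenyl)-6-(4-methoxy-2-oxo-2H-pyran-6-yl)-5-methylchroman-2-one (CNP0207475.1)
Conditions: H2 (1 atm), 10% Pd/C, EtOAc/THF, rt
Reagents that add atoms: none
Why: Hydrogenolysis of both benzyl aryl ethers under neutral conditions; C4 carries no heteroatom and no acidic hydrogen, so the stereocentre is not touched, and the aromatic ring D is reduced far more slowly than the O-benzyl bonds are cleaved.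

Compound list
1 | 4-bromo-2-fluoro-6-methylbenzaldehyde | O=Cc1c(F)cc(Br)cc1C | starting material
2 | 2-(benzyloxy)-4-bromo-6-methylbenzaldehyde | O=Cc1c(C)cc(Br)cc1OCc1ccccc1 | intermediate
3 | 6-(benzyloxy)-4-bromo-3-iodo-2-methylbenzaldehyde | O=Cc1c(C)c(I)c(Br)cc1OCc1ccccc1 | intermediate
4 | methyl (E)-3-methoxybut-2-enoate | CO/C(C)=C/C(=O)OC | starting material
5 | lithium dienolate of 4 | [Li+].[O-]C(OC)=CC(OC)=C | intermediate
6 | rac-6-[6-(benzyloxy)-4-bromo-3-iodo-2-methylphenyl]-4-methoxy-5,6-dihydro-2H-pyran-2-one | COC1=CC(=O)OC(C1)c1c(C)c(I)c(Br)cc1OCc1ccccc1 | intermediate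
7 | 6-[6-(benzyloxy)-4-bromo-3-iodo-2-methylphenyl]-4-methoxy-2H-pyran-2-one | COc1cc(-c2c(C)c(I)c(Br)cc2OCc2ccccc2)oc(=O)c1 | intermediate
8 | 6-[6-(benzyloxy)-4-bromo-3-ethenyl-2-methylphenyl]-4-methoxy-2H-pyran-2-one | COc1cc(-c2c(C)c(C=C)c(Br)cc2OCc2ccccc2)oc(=O)c1 | intermediate
9 | carbon dioxide | O=C=O | starting material
10 | 6-{6-(benzyloxy)-3-[2-(9-borabicyclo[3.3.1]nonan-9-yl)ethyl]-4-bromo-2-methylphenyl}-4-methoxy-2H-pyran-2-one | COc1cc(-c2c(C)c(CCB3C4CCCC3CCC4)c(Br)cc2OCc2ccccc2)oc(=O)c1 | intermediate
11 | potassium 3-[4-(benzyloxy)-6-bromo-3-(4-methoxy-2-oxo-2H-pyran-6-yl)-2-methylphenyl]propanoate | [K+].COc1cc(-c2c(C)c(CCC(=O)[O-])c(Br)cc2OCc2ccccc2)oc(=O)c1 | intermediate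
12 | 7-(benzyloxy)-6-(4-methoxy-2-oxo-2H-pyran-6-yl)-5-methylchroman-2-one | COc1cc(-c2c(OCc3ccccc3)cc3c(c2C)CCC(=O)O3)oc(=O)c1 | intermediate
13 | 7-(benzyloxy)-6-(4-methoxy-2-oxo-2H-pyran-6-yl)-5-methyl-2H-chromen-2-one | COc1cc(-c2c(OCc3ccccc3)cc3c(c2C)C=CC(=O)O3)oc(=O)c1 | intermediate
14 | [4-(benzyloxy)phenyl]boronic acid | OB(O)c1ccc(OCc2ccccc2)cc1 | starting material
15 | (4R)-7-(benzyloxy)-4-[4-(benzyloxy)phenyl]-6-(4-methoxy-2-oxo-2H-pyran-6-yl)-5-methylchroman-2-one | COc1cc(-c2c(OCc3ccccc3)cc3c(c2C)[C@@H](c2ccc(OCc4ccccc4)cc2)CC(=O)O3)oc(=O)c1 | intermediate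
16 | (4R)-7-hydroxy-4-(4-hydroxyphenyl)-6-(4-methoxy-2-oxo-2H-pyran-6-yl)-5-methylchroman-2-one | COc1cc(-c2c(O)cc3c(c2C)[C@@H](c2ccc(O)cc2)CC(=O)O3)oc(=O)c1 | target

Total step count: 9. Longest linear sequence: 9 steps (1 to 16).

Steps most likely to fail

Step 6.
- What may go wrong: boron-to-copper transfer or CO2 insertion is outrun by protodeboronation. Alternatively the cascade stalls after the carboxylation, because the copper carboxylate does not add to the hindered C8a–Br bond before ring D degrades at 120 °C.
- Fallback (sets out from 8, comes back at 12): the two bond formations are separated and the C–O bond is handed to another metal. Compound 8 is hydroborated to 10 and carboxylated under the known copper conditions at 100 °C to 11. Acidic work-up gives 3-[4-(benzyloxy)-6-bromo-3-(4-methoxy-2-oxo-2H-pyran-6-yl)-2-methylphenyl]propanoic acid F1. This acid is then closed to 12 at room temperature by the known nickel/photosensitiser coupling of aryl bromides with carboxylic acids (NiBr2·glyme, 4,4'-di-tert-butyl-2,2'-bipyridine, Ir(ppy)3, N-tert-butylisopropylamine, DMF, blue light). In that coupling the C–O reductive elimination takes place from an excited nickel aryl carboxylate.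

Step 8.
- What may go wrong: insertion of the C3=C4 bond into the aryl–rhodium bond is slowed by the peri methyl group on C5 and by the donor on C7. Hydrolytic loss of the boronic acid then wins, or the facial selectivity erodes.
- Fallback (sets out from 13, comes back at 15): the aryl group is put on first and the stereocentre is set by hydride delivery instead of aryl delivery. Oxidative Heck arylation of 13 with 14 (Pd(OAc)2, 1,10-phenanthroline, O2, DMF, 80 °C) gives 7-(benzyloxy)-4-[4-(benzyloxy)phenyl]-6-(4-methoxy-2-oxo-2H-pyran-6-yl)-5-methyl-2H-chromen-2-one F2. Enantioselective copper hydride 1,4-reduction with pinacolborane (CuCl, NaOtBu, DTBM-SEGPHOS of the matching hand, HBpin, toluene, rt, aqueous work-up) then gives 15.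

Step 4.
- What may go wrong: hydride abstraction is slow beside the doubly ortho-substituted, halogen-laden aryl group, so that oxidation of the benzyl ether or of the aryl methyl group competes.
- Fallback (sets out from 3, comes back at 7): the aryl carbon enters ring D at the acid oxidation level, so no dehydrogenation is needed. Pinnick oxidation of 3 (NaClO2, NaH2PO4, 2-methylbut-2-ene, tBuOH/H2O) gives 6-(benzyloxy)-4-bromo-3-iodo-2-methylbenzoic acid F3. SOCl2 (cat. DMF, toluene, 60 °C) gives 6-(benzyloxy)-4-bromo-3-iodo-2-methylbenzoyl chloride F4. γ-Acylation of dienolate 5 (2 equiv, THF, -78 °C) gives methyl (E)-5-[6-(benzyloxy)-4-bromo-3-iodo-2-methylphenyl]-3-methoxy-5-oxopent-2-enoate F5. DBU in toluene then closes the enol oxygen onto the cis ester to give 7.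

Further compounds
F1 | step 6 | 3-[4-(benzyloxy)-6-bromo-3-(4-methoxy-2-oxo-2H-pyran-6-yl)-2-methylphenyl]propanoic acid | COc1cc(-c2c(C)c(CCC(=O)O)c(Br)cc2OCc2ccccc2)oc(=O)c1
F2 | step 8 | 7-(benzyloxy)-4-[4-(benzyloxy)phenyl]-6-(4-methoxy-2-oxo-2H-pyran-6-yl)-5-methyl-2H-chromen-2-one | COc1cc(-c2c(OCc3ccccc3)cc3c(c2C)C(c2ccc(OCc4ccccc4)cc2)=CC(=O)O3)oc(=O)c1
F3 | step 4 | 6-(benzyloxy)-4-bromo-3-iodo-2-methylbenzoic acid | OC(=O)c1c(C)c(I)c(Br)cc1OCc1ccccc1
F4 | step 4 | 6-(benzyloxy)-4-bromo-3-iodo-2-methylbenzoyl chloride | ClC(=O)c1c(C)c(I)c(Br)cc1OCc1ccccc1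
F5 | step 4 | methyl (E)-5-[6-(benzyloxy)-4-bromo-3-iodo-2-methylphenyl]-3-methoxy-5-oxopent-2-enoate | COC(=O)/C=C(/OC)CC(=O)c1c(C)c(I)c(Br)cc1OCc1ccccc1
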